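## Analysis of the target

The target 22 is a spiro tricycle. A 3,4,5-trimethoxybenzene (ring A, arene C1–C6) is fused through C1 and C2 to a seven-membered carbocycle (ring C: C7, C8, C8′, C7′, C1′). C1′ is also the spiro atom of a 2,6-dimethoxycyclohexa-2,5-dienone (ring B: C1′, C2′H=C3′(OMe), C4′=O, C5′(OMe)=C6′H).

Ring C carries three contiguous stereocentres: C7 (R, secondary benzylic alcohol), C8 (S, methyl) and C8′ (R, methyl). On the ring the hydroxyl is trans to the C8 methyl and the two methyls are trans to each other. In an open-chain zigzag C7–C8–C8′–C7′ this is the all-syn triad. C1′ is quaternary but not stereogenic, because ring B has a mirror plane through C1′ and C4′.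

The sensitive groups are the cross-conjugated dienone (dienone–phenol rearrangement in acid, attack by nucleophiles and reductants) and the electron-rich benzylic alcohol (ionisation, elimination, lactol formation with any carbonyl on C1′).

The synthesis is hard for three reasons. The quaternary C1′ sits on arene C2 next to the C3 methoxy group. The ring is medium-sized. The trans-dimethyl pattern is the one that open-chain hydroboration of a 2-methylallyl unit next to C8 would not give: by allylic strain it should give the cis isomer.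

The strategy rests on the symmetry of ring B. C3′–C4′–C5′ with their three oxygens are the skeleton of 1,3-dimethoxyacetone, and C1′ can be the α-carbon of an aryl-substituted aldehyde whose formyl carbon becomes C2′. Ring B can therefore be built last, by a Michael–aldol annulation on a finished ring A/ring C aldehyde.

## Retrosynthetic reasoning

**22 to 21.** The C7 hydroxyl is unmasked last from silyl ether 21. A silyl group is needed from the moment a carbonyl sits on C1′, since a free C7–OH would close a lactol onto it. It falls to buffered fluoride, which leaves the dienone alone.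

**21 to 19.** The C5′=C6′ double bond is cut back to the CH(OMe)–CH2 side of enone 19. Forward, a kinetic enolate at C5′ is silylated (20) and dehydrogenated (Saegusa–Ito). This is the step that makes ring B symmetric, so the configurations at C1′ and C5′ in 19 are irrelevant.

**19 to 12 and 16 (key disconnection).** Ring B is cut at C1′–C6′ and C2′=C3′. This gives aldehyde 12 (C1′ as α-carbon, CHO as C2′) and vinyl ketone 16 (C3′ to C6′ with both methoxy groups). Both bonds form in one operation through 17 and 18, and no stereocentre has to be controlled. Cutting elsewhere in ring B would break its symmetry-derived match with a three-carbon ketone. Forward, the hindered tertiary enolate of 12 must add through carbon to 16, and the methoxymethyl carbon must then condense with the formyl group.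

**16 to 15, 14 and 13.** The sensitive α-methoxy vinyl ketone 16 is not stored. It is released in the flask from ammonium salt 15, which comes from Mannich base 14 and symmetric ketone 13.

**12 to 11 and 10.** The formyl carbon is removed to ketone 10. Forward this is a methoxymethylene Wittig reaction to 11 and hydrolysis. Both C1′ epimers of 12 are acceptable, because C1′ becomes an enolate.

**10 to 8.** Ring C is opened at arene C2–C1′. Forward, bromine–lithium exchange on 8 gives aryllithium 9, which acylates itself on the Weinreb amide. The bromine marks C2 and the amide stops at the ketone stage.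

**8 to 7 and 6.** The amide and the C7 oxygen are tied back into δ-lactone 6. Forward this is aminolysis to 7 and silylation.

**6 to 5.** The C8′–CH3 bond is cut. In the six-membered lactone a methyl cuprate should enter anti to the neighbouring C5 methyl, which gives exactly the trans-dimethyl relationship. The ring template is used instead of open-chain hydroboration for this reason.

**5 to 4 and 3.** The lactone C=C is cut by ring-closing metathesis logic to acrylate 4, the ester of homoallylic alcohol 3.

**3 to 1 and 2.** The C7–C8 bond is cut. Forward, a catalytic asymmetric Z-crotylboration of aldehyde 1 with boronate 2 sets C7 and C8 (syn) in the first step.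

## Alternatives that were turned down

**Alternative 1:** Ring C is cut at C1′–C7′ and C7–arene C1, giving the 4-aryl quinol A2 and the diene A3. Forward, a Lewis acid ionises A2; A3 adds with one terminus to C1′ and the allyl cation closes on the arene in a (4+3) sense to the achiral spirodienone A1.
- For: two simple achiral pieces give ring C and the quaternary centre at once, with ring B already at the dienone level. In steps to the ring system this is clearly shorter than the chosen route.
- Against: A1 has no stereocentre. The trans-dimethyl pair would need net anti addition of hydrogen to a tetrasubstituted C8=C8′ alkene beside a more reducible dienone, with enantiocontrol. C7 would need a face-selective benzylic C–H oxidation. The cation of A2 also carries charge on the methoxy-bearing C3′/C5′, so the site of attack is uncertain.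
- Comparison: the chosen strategy spends more steps but fixes C7, C8 and C8′ early with well-understood models.

**Alternative 2:** Both C–CH3 bonds are cut, leading to the ring C enone A5. Forward, a copper–phosphoramidite-catalysed addition of a methylzinc reagent to C8′ is followed by methylation of the zinc enolate at C8, giving the trans-dimethyl ketone A4; the C7 ketone is then reduced.
- For: one catalytic step sets two stereocentres, and the trans relationship follows from anti alkylation. In stereocentre economy this is stronger than the chosen route.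
- Against: A5 has three enone units, and the organometallic reagent meets the dienone of ring B. Methylzinc reagents are sluggish, zinc enolates methylate poorly, and C8 is epimerisable. The C7 reduction must be both face- and chemoselective. A5 still needs its own synthesis, including the spiro centre.
- Comparison: the chosen strategy keeps all organometallic chemistry away from ring B by making it last.

**Alternative 3:** Both arene–ring C bonds are cut. Forward, fluoride releases the aryne from silyl triflate A8; the enolate carbon of keto ester A7 adds to the aryne carbon remote from methoxy, the aryl anion attacks the ketone, and fragmentation gives the ring-expanded keto ester A6.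
- For: it is convergent, the aryne regiochemistry fits, and the C2 symmetry of the parent ketone of A7 removes any regiochemical question. As a route to a C1′ ketone it is about as good as the route to 10.
- Against: C7 arrives bearing an ester, not an oxygen. Turning it into a configurationally defined alcohol costs several uncertain steps, and enantiopure A7 is not a commodity. Ring B is not addressed at all; A6 would still need the homologation and annulation used here.
- Comparison: the chosen route brings in the C7 oxygen with its configuration in step 1.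

Key step: step 12

Remark: atom labels follow lignan numbering (arene C1–C6, C7, C8, C8′, C7′, ring B C1′–C6′); (R)-TRIP is assumed to be the catalyst enantiomer that sends the crotyl group to the Re face of aryl aldehydes, and 1, 2 and 13 are taken as purchasable.

## Route

Step 1
Reactants: 1 2-bromo-3,4,5-trimethoxybenzaldehyde; 2 (Z)-crotylboronic acid pinacol ester
Product: 3 (1R,2S)-1-(2-bromo-3,4,5-trimethoxyphenyl)-2-methylbut-3-en-1-ol
Conditions: (R)-TRIP [(R)-3,3′-bis(2,4,6-triisopropylphenyl)-1,1′-binaphthyl-2,2′-diyl hydrogen phosphate] (5 mol%), 4 Å molecular sieves, toluene, −30 °C; aqueous work-up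
Reagents that add atoms: none
Why: Chiral phosphoric acid-catalysed crotylboration through a closed chair transition state; the Z geometry of 2 should translate into the 7,8-syn relationship and the catalyst into Re-face attack, setting C7 (R) and C8 (S) together.

Step 2
Reactants: 3 (1R,2S)-1-(2-bromo-3,4,5-trimethoxyphenyl)-2-methylbut-3-en-1-ol
Product: 4 (1R,2S)-1-(2-bromo-3,4,5-trimethoxyphenyl)-2-methylbut-3-en-1-yl prop-2-enoate
Conditions: acryloyl chloride, i-Pr2NEt, DMAP (cat.), CH2Cl2, −20 to 0 °C
Reagents that add atoms: acryloyl chloride C=CC(=O)Cl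
Why: DMAP-catalysed O-acylation of the secondary benzylic alcohol; no stereocentre is touched.

Step 3
Reactants: 4 (1R,2S)-1-(2-bromo-3,4,5-trimethoxyphenyl)-2-methylbut-3-en-1-yl prop-2-enoate
Product: 5 (5S,6R)-6-(2-bromo-3,4,5-trimethoxyphenyl)-5-methyl-5,6-dihydro-2H-pyran-2-one
Conditions: second-generation Grubbs catalyst RuCl2(=CHPh)(PCy3)(H2IMes) (5 mol%), CH2Cl2 (0.01 M), 40 °C
Reagents that add atoms: none
Why: Ring-closing metathesis of an acrylate with a monosubstituted alkene to a six-membered unsaturated lactone, driven by loss of ethene; the aryl bromide is inert.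

Step 4
Reactants: 5 (5S,6R)-6-(2-bromo-3,4,5-trimethoxyphenyl)-5-methyl-5,6-dihydro-2H-pyran-2-one
Product: 6 (4R,5S,6R)-6-(2-bromo-3,4,5-trimethoxyphenyl)-4,5-dimethyloxan-2-one
Conditions: Me2CuLi (2 equiv), Et2O, −78 to −40 °C; aqueous NH4Cl
Reagents that add atoms: lithium dimethylcuprate [Li+].C[Cu-]C
Why: Conjugate addition of a Gilman cuprate to an α,β-unsaturated δ-lactone; in the half-chair with the aryl group pseudoequatorial the C5 methyl is pseudoaxial, so the new methyl should enter C4 anti to it by axial attack, setting C8′ (R) trans to the C8 methyl. At this temperature the electron-rich aryl bromide should not exchange.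

Step 5
Reactants: 6 (4R,5S,6R)-6-(2-bromo-3,4,5-trimethoxyphenyl)-4,5-dimethyloxan-2-one
Product: 7 (3R,4S,5R)-5-(2-bromo-3,4,5-trimethoxyphenyl)-5-hydroxy-N-methoxy-N,3,4-trimethylpentanamide
Conditions: MeONHMe·HCl, i-PrMgCl, THF, −20 to 0 °C; aqueous NH4Cl
Reagents that add atoms: N,O-dimethylhydroxylamine hydrochloride CNOC.Cl
Why: Weinreb aminolysis of the lactone by the chloromagnesium amide; C8′ is β to the carbonyl and cannot epimerise, and 7 is silylated at once to forestall relactonisation.

Step 6
Reactants: 7 (3R,4S,5R)-5-(2-bromo-3,4,5-trimethoxyphenyl)-5-hydroxy-N-methoxy-N,3,4-trimethylpentanamide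
Product: 8 (3R,4S,5R)-5-(2-bromo-3,4,5-trimethoxyphenyl)-5-[(tert-butyldimethylsilyl)oxy]-N-methoxy-N,3,4-trimethylpentanamide
Conditions: TBSOTf, 2,6-lutidine, CH2Cl2, −78 to 0 °C
Reagents that add atoms: tert-butyldimethylsilyl trifluoromethanesulfonate CC(C)(C)[Si](C)(C)OS(=O)(=O)C(F)(F)F
Why: Silylation of a hindered secondary benzylic alcohol with the silyl triflate; the ether later blocks hemiketal and lactol formation with the C1′ carbonyl.

Step 7
Reactants: 8 (3R,4S,5R)-5-(2-bromo-3,4,5-trimethoxyphenyl)-5-[(tert-butyldimethylsilyl)oxy]-N-methoxy-N,3,4-trimethylpentanamide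
Product: 10 (7R,8S,9R)-9-[(tert-butyldimethylsilyl)oxy]-2,3,4-trimethoxy-7,8-dimethyl-6,7,8,9-tetrahydro-5H-benzo[7]annulen-5-one, via aryllithium 9 (not isolated)
Conditions: t-BuLi (2.1 equiv), THF, −78 °C; aqueous NH4Cl
Reagents that add atoms: none
Why: Parham cyclization: bromine–lithium exchange is faster than attack of t-BuLi on the amide, and aryllithium 9 adds to the Weinreb amide (7-exo-trig) to a chelated tetrahedral intermediate that gives the ketone only on work-up. Ring C is closed at arene C2–C1′.

Step 8
Reactants: 10 (7R,8S,9R)-9-[(tert-butyldimethylsilyl)oxy]-2,3,4-trimethoxy-7,8-dimethyl-6,7,8,9-tetrahydro-5H-benzo[7]annulen-5-one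
Product: 11 (7R,8S,9R)-9-[(tert-butyldimethylsilyl)oxy]-2,3,4-trimethoxy-5-(methoxymethylidene)-7,8-dimethyl-6,7,8,9-tetrahydro-5H-benzo[7]annulene (E/Z mixture)
Conditions: MeOCH2PPh3Cl, KN(SiMe3)2, THF, 0 °C to rt
Reagents that add atoms: (methoxymethyl)triphenylphosphonium chloride COC[P+](c1ccccc1)(c1ccccc1)c1ccccc1.[Cl-]
Why: Wittig methoxymethylenation of an aryl ketone, the standard one-carbon homologation of benzo-fused cyclic ketones; the enol ether geometry is irrelevant.

Step 9
Reactants: 11 (7R,8S,9R)-9-[(tert-butyldimethylsilyl)oxy]-2,3,4-trimethoxy-5-(methoxymethylidene)-7,8-dimethyl-6,7,8,9-tetrahydro-5H-benzo[7]annulene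
Product: 12 (7R,8S,9R)-9-[(tert-butyldimethylsilyl)oxy]-2,3,4-trimethoxy-7,8-dimethyl-6,7,8,9-tetrahydro-5H-benzo[7]annulene-5-carbaldehyde (both C5 epimers)
Conditions: 1 M aqueous HCl, THF, 0 °C to rt, short reaction time
Reagents that add atoms: water O
Why: Acid-catalysed enol ether hydrolysis (protonation at C1′, hydration of the oxocarbenium ion, loss of methanol); the hindered secondary silyl ether should survive brief dilute acid, and the C1′ configuration is of no consequence.

Step 10
Reactants: 13 1,3-dimethoxypropan-2-one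
Product: 14 4-(dimethylamino)-1,3-dimethoxybutan-2-one (racemic)
Conditions: [CH2=NMe2]I, MeCN, 60 °C, 13 in excess; aqueous NaHCO3
Reagents that add atoms: N,N-dimethylmethyleneiminium iodide C=[N+](C)C.[I-]
Why: Mannich reaction of the enol of a symmetric ketone with a preformed iminium salt; excess ketone should suppress double aminomethylation.

Step 11
Reactants: 14 4-(dimethylamino)-1,3-dimethoxybutan-2-one
Product: 15 2,4-dimethoxy-N,N,N-trimethyl-3-oxobutan-1-aminium iodide (racemic)
Conditions: MeI, Et2O, 0 °C to rt
Reagents that add atoms: iodomethane CI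
Why: Menshutkin quaternisation of the tertiary amine, giving a storable salt that releases the vinyl ketone only on treatment with base.

Step 12
Reactants: 12 (7R,8S,9R)-9-[(tert-butyldimethylsilyl)oxy]-2,3,4-trimethoxy-7,8-dimethyl-6,7,8,9-tetrahydro-5H-benzo[7]annulene-5-carbaldehyde; 15 2,4-dimethoxy-N,N,N-trimethyl-3-oxobutan-1-aminium iodide
Product: 19 (7R,8S,9R)-9-[(tert-butyldimethylsilyl)oxy]-2,3,3′,4,5′-pentamethoxy-7,8-dimethyl-6,7,8,9-tetrahydrospiro[benzo[7]annulene-5,1′-cyclohex[2]en]-4′-one (mixture of C1′/C5′ epimers), via 1,3-dimethoxybut-3-en-2-one 16 (not isolated), via Michael keto aldehyde 17 (not isolated), via aldol 18 (not isolated)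
Conditions: KOt-Bu (2.2 equiv), t-BuOH/THF, degassed, 0 °C, 15 (1.5 equiv) added in portions; then 50 °C
Reagents that add atoms: none
Why: KOt-Bu eliminates trimethylamine from 15 (E1cB) to release vinyl ketone 16 at low stationary concentration and converts 12 into its tertiary aryl-substituted enolate; conjugate addition of C1′ to the unsubstituted terminus of 16 forms the C1′–C6′ bond and the quaternary centre of keto aldehyde 17. Enolisation of 17 at the methoxymethyl carbon C3′ and aldol addition to the now non-enolisable formyl carbon C2′ closes ring B as 18 in a 6-(enolexo)-exo-trig mode, and E1cB loss of water gives the 2-methoxy enone 19. The closest known reaction type is the Robinson annulation of α-aryl aldehydes with vinyl ketones to 4-aryl-4-alkylcyclohexenones, including annulations with methoxymethyl vinyl ketone that end in 2-methoxycyclohexenones. The new centres C1′ and C5′ are under no control and need none, since both cease to be stereogenic once C5′=C6′ is introduced; C7, C8 and C8′ bear no acidic hydrogen and are carried through. The step needs C- over O-alkylation of the enolate (the acceptor is soft and O-addition is reversible), attack at C1′ despite the flanking C3 methoxy group (the partner is an unhindered CH2 terminus), and one aldol regiochemistry, which is secured because C5′ could reach the aldehyde only through a four-membered ring. The C7 silyl ether prevents lactol formation with the formyl group, and exclusion of oxygen prevents autoxidative deformylation of the enolate.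

Step 13
Reactants: 19 (7R,8S,9R)-9-[(tert-butyldimethylsilyl)oxy]-2,3,3′,4,5′-pentamethoxy-7,8-dimethyl-6,7,8,9-tetrahydrospiro[benzo[7]annulene-5,1′-cyclohex[2]en]-4′-one
Product: 21 (7R,8S,9R)-9-[(tert-butyldimethylsilyl)oxy]-2,3,3′,4,5′-pentamethoxy-7,8-dimethyl-6,7,8,9-tetrahydrospiro[benzo[7]annulene-5,1′-cyclohexa[2,5]dien]-4′-one, via trimethylsilyl dienol ether 20 (not isolated)
Conditions: LiN(i-Pr)2, Me3SiCl, THF, −78 °C; then Pd(OAc)2 (1.1 equiv), MeCN, rt
Reagents that add atoms: none
Why: Saegusa–Ito dehydrogenation: the only enolisable position of 19 is C5′, its silyl enol ether 20 transfers to divalent palladium, and β-hydride elimination from C6′ gives the cross-conjugated dienone. Ring B becomes symmetric and the C1′ and C5′ centres disappear.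

Step 14
Reactants: 21 (7R,8S,9R)-9-[(tert-butyldimethylsilyl)oxy]-2,3,3′,4,5′-pentamethoxy-7,8-dimethyl-6,7,8,9-tetrahydrospiro[benzo[7]annulene-5,1′-cyclohexa[2,5]dien]-4′-one
Product: 22 (7R,8S,9R)-9-hydroxy-2,3,3′,4,5′-pentamethoxy-7,8-dimethyl-6,7,8,9-tetrahydrospiro[benzo[7]annulene-5,1′-cyclohexa[2,5]dien]-4′-one (target CNP0288561.1)
Conditions: HF·pyridine, pyridine/THF, 0 °C to rt
Reagents that add atoms: none
Why: Fluoride-driven desilylation under buffered, weakly acidic conditions, which should neither trigger dienone–phenol rearrangement nor generate an alkoxide that could add to ring B.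

## Compound list

1 | 2-bromo-3,4,5-trimethoxybenzaldehyde | COc1cc(C=O)c(Br)c(OC)c1OC | starting material
2 | (Z)-crotylboronic acid pinacol ester, 2-[(Z)-but-2-en-1-yl]-4,4,5,5-tetramethyl-1,3,2-dioxaborolane | C/C=C\CB1OC(C)(C)C(C)(C)O1 | starting material
3 | (1R,2S)-1-(2-bromo-3,4,5-trimethoxyphenyl)-2-methylbut-3-en-1-ol (syn homoallylic alcohol) | C=C[C@H](C)[C@@H](O)c1cc(OC)c(OC)c(OC)c1Br | intermediate
4 | (1R,2S)-1-(2-bromo-3,4,5-trimethoxyphenyl)-2-methylbut-3-en-1-yl prop-2-enoate | C=C[C@H](C)[C@@H](OC(=O)C=C)c1cc(OC)c(OC)c(OC)c1Br | intermediate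
5 | (5S,6R)-6-(2-bromo-3,4,5-trimethoxyphenyl)-5-methyl-5,6-dihydro-2H-pyran-2-one (cis-5,6) | O=C1C=C[C@H](C)[C@@H](O1)c2cc(OC)c(OC)c(OC)c2Br | intermediate
6 | (4R,5S,6R)-6-(2-bromo-3,4,5-trimethoxyphenyl)-4,5-dimethyloxan-2-one (4,5-trans, 5,6-cis) | O=C1C[C@@H](C)[C@H](C)[C@@H](O1)c2cc(OC)c(OC)c(OC)c2Br | intermediate
7 | (3R,4S,5R)-5-(2-bromo-3,4,5-trimethoxyphenyl)-5-hydroxy-N-methoxy-N,3,4-trimethylpentanamide | CON(C)C(=O)C[C@@H](C)[C@H](C)[C@@H](O)c1cc(OC)c(OC)c(OC)c1Br | intermediate
8 | (3R,4S,5R)-5-(2-bromo-3,4,5-trimethoxyphenyl)-5-[(tert-butyldimethylsilyl)oxy]-N-methoxy-N,3,4-trimethylpentanamide | CON(C)C(=O)C[C@@H](C)[C@H](C)[C@@H](O[Si](C)(C)C(C)(C)C)c1cc(OC)c(OC)c(OC)c1Br | intermediate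
9 | aryllithium of 8 (lithium in place of bromine at arene C2) | CON(C)C(=O)C[C@@H](C)[C@H](C)[C@@H](O[Si](C)(C)C(C)(C)C)c1cc(OC)c(OC)c(OC)c1[Li] | intermediate (not isolated)
10 | (7R,8S,9R)-9-[(tert-butyldimethylsilyl)oxy]-2,3,4-trimethoxy-7,8-dimethyl-6,7,8,9-tetrahydro-5H-benzo[7]annulen-5-one (C1′ ketone) | O=C1C[C@@H](C)[C@H](C)[C@@H](O[Si](C)(C)C(C)(C)C)c2cc(OC)c(OC)c(OC)c12 | intermediate
11 | (7R,8S,9R)-9-[(tert-butyldimethylsilyl)oxy]-2,3,4-trimethoxy-5-(methoxymethylidene)-7,8-dimethyl-6,7,8,9-tetrahydro-5H-benzo[7]annulene (E/Z mixture) | COC=C1C[C@@H](C)[C@H](C)[C@@H](O[Si](C)(C)C(C)(C)C)c2cc(OC)c(OC)c(OC)c12 | intermediate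
12 | (7R,8S,9R)-9-[(tert-butyldimethylsilyl)oxy]-2,3,4-trimethoxy-7,8-dimethyl-6,7,8,9-tetrahydro-5H-benzo[7]annulene-5-carbaldehyde (both C5 epimers) | O=CC1C[C@@H](C)[C@H](C)[C@@H](O[Si](C)(C)C(C)(C)C)c2cc(OC)c(OC)c(OC)c12 | intermediate
13 | 1,3-dimethoxypropan-2-one | COCC(=O)COC | starting material
14 | 4-(dimethylamino)-1,3-dimethoxybutan-2-one (racemic) | COCC(=O)C(OC)CN(C)C | intermediate
15 | 2,4-dimethoxy-N,N,N-trimethyl-3-oxobutan-1-aminium iodide (racemic) | COCC(=O)C(OC)C[N+](C)(C)C.[I-] | intermediate
16 | 1,3-dimethoxybut-3-en-2-one | COCC(=O)C(=C)OC | intermediate (not isolated)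
17 | (7R,8S,9R)-9-[(tert-butyldimethylsilyl)oxy]-5-(2,4-dimethoxy-3-oxobutyl)-2,3,4-trimethoxy-7,8-dimethyl-6,7,8,9-tetrahydro-5H-benzo[7]annulene-5-carbaldehyde (epimers) | O=CC1(CC(OC)C(=O)COC)C[C@@H](C)[C@H](C)[C@@H](O[Si](C)(C)C(C)(C)C)c2cc(OC)c(OC)c(OC)c12 | intermediate (not isolated)
18 | spiro aldol: ring B as 2′-hydroxy-3′,5′-dimethoxycyclohexan-4′-one on the silylated ring A/ring C unit (epimers) | COC1C(O)C2(CC(OC)C1=O)C[C@@H](C)[C@H](C)[C@@H](O[Si](C)(C)C(C)(C)C)c1cc(OC)c(OC)c(OC)c12 | intermediate (not isolated)
19 | (7R,8S,9R)-9-[(tert-butyldimethylsilyl)oxy]-2,3,3′,4,5′-pentamethoxy-7,8-dimethyl-6,7,8,9-tetrahydrospiro[benzo[7]annulene-5,1′-cyclohex[2]en]-4′-one (epimers at C1′ and C5′) | COC1=CC2(CC(OC)C1=O)C[C@@H](C)[C@H](C)[C@@H](O[Si](C)(C)C(C)(C)C)c1cc(OC)c(OC)c(OC)c12 | intermediate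
20 | 4′-trimethylsilyloxy-3′,5′-dimethoxycyclohexa-2′,4′-diene form of 19 (trimethylsilyl dienol ether) | COC1=CC2(CC(OC)=C1O[Si](C)(C)C)C[C@@H](C)[C@H](C)[C@@H](O[Si](C)(C)C(C)(C)C)c1cc(OC)c(OC)c(OC)c12 | intermediate (not isolated)
21 | (7R,8S,9R)-9-[(tert-butyldimethylsilyl)oxy]-2,3,3′,4,5′-pentamethoxy-7,8-dimethyl-6,7,8,9-tetrahydrospiro[benzo[7]annulene-5,1′-cyclohexa[2,5]dien]-4′-one | COC1=CC2(C=C(OC)C1=O)C[C@@H](C)[C@H](C)[C@@H](O[Si](C)(C)C(C)(C)C)c1cc(OC)c(OC)c(OC)c12 | intermediate
22 | (7R,8S,9R)-9-hydroxy-2,3,3′,4,5′-pentamethoxy-7,8-dimethyl-6,7,8,9-tetrahydrospiro[benzo[7]annulene-5,1′-cyclohexa[2,5]dien]-4′-one (lignan numbering 7R,8S,8′R) | COC1=CC2(C=C(OC)C1=O)C[C@@H](C)[C@H](C)[C@@H](O)c1cc(OC)c(OC)c(OC)c12 | target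

## Step count and least certain steps

Total: 14 steps. Longest linear sequence: 12 steps (steps 1–9, 12, 13, 14); steps 10 and 11 form the two-step side branch.

**Step 12 (key step).** The most likely failure is that conjugate addition does not keep pace with consumption of the acceptor. The α-methoxy group makes 16 a weaker and more base-sensitive Michael acceptor than a simple vinyl ketone, and the enolate carbon is hindered, so oligomerisation of 16 or retro-Michael loss could dominate. The fallback moves the C5′ oxygen to a later stage. Aldehyde 12 would be annulated under the same base conditions with the established reagent 1-methoxybut-3-en-2-one to the spiro 2-methoxycyclohexenone F1. The enolate of F1 at C5′ (KN(SiMe3)2, THF, −78 °C) would be hydroxylated with 2-(phenylsulfonyl)-3-phenyloxaziridine to the α′-hydroxy enone F2. O-methylation (MeI, Ag2O) would return to the route at 19.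

**Step 7.** The aryllithium may be lost before it cyclises, either by proton transfer from the amide α-CH2 or by 1,4-migration of the silyl group from oxygen to the lithiated carbon, since a seven-membered ring closes slowly. The fallback avoids the organolithium and the ketone altogether.
- Lactone 6 would be reduced (i-Bu2AlH, −78 °C) to the lactol (4R,5S,6R)-6-(2-bromo-3,4,5-trimethoxyphenyl)-4,5-dimethyloxan-2-ol F3.
- Methylenation (Ph3P=CH2) would give (1R,2S,3R)-1-(2-bromo-3,4,5-trimethoxyphenyl)-2,3-dimethylhex-5-en-1-ol F4, which would be silylated to its tert-butyldimethylsilyl ether F5.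
- A 7-exo-trig Heck cyclisation (Pd(OAc)2, P(o-tol)3, Et3N, MeCN, 80 °C) would give the 5-methylidene benzo[7]annulene F6.
- Hydroboration–oxidation (9-BBN, then NaBO3) would give the primary alcohol F7, and Dess–Martin oxidation would rejoin the route at 12.

**Step 8.** Enolisation of the hindered, peri-methoxy-flanked ketone by the basic ylide may outrun olefination, and the acid of step 9 may also start to cleave or ionise the benzylic silyl ether. The fallback sets out from 10. Reductive cyanation with TosMIC (KOt-Bu, DME/EtOH) would give the 5-carbonitrile F8, and partial reduction (i-Bu2AlH, toluene, −78 °C, then mild hydrolysis of the imine) would return to the route at 12 without any acidic enol ether hydrolysis.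

**Step 13.** Transfer of the tetrasubstituted, methoxy-bearing silyl enol ether to palladium may be slow, so that protodesilylation back to 19 competes. The fallback sets out from 19. The lithium enolate (LiN(i-Pr)2, −78 °C) would be selenenylated with PhSeCl to the 5′-phenylselanyl ketone F9. Oxidation (H2O2, pyridine, CH2Cl2, 0 °C) and syn elimination of the selenoxide toward C6′, the only carbon with a β-hydrogen, would return to the route at 21.

**Step 1.** The ortho-bromo substituent may erode face selectivity in the catalytic crotylboration, which would carry through as lower enantiomeric purity of all later compounds. The fallback sets out from 1 and uses an auxiliary.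
- A boron-mediated Evans syn aldol reaction (Bu2BOTf, i-Pr2NEt) with (R)-4-benzyl-3-propanoyloxazolidin-2-one would give the aldol adduct F10.
- LiBH4 would cleave the auxiliary to (1R,2S)-1-(2-bromo-3,4,5-trimethoxyphenyl)-2-methylpropane-1,3-diol F11.
- Selective oxidation of the primary alcohol (TEMPO, PhI(OAc)2) would give the hydroxy aldehyde F12, and methylenation (Ph3P=CH2) would return to the route at 3.

## Further compounds

F1 | step 12 | (7R,8S,9R)-9-[(tert-butyldimethylsilyl)oxy]-2,3,3′,4-tetramethoxy-7,8-dimethyl-6,7,8,9-tetrahydrospiro[benzo[7]annulene-5,1′-cyclohex[2]en]-4′-one (C1′ epimers) | COC1=CC2(CCC1=O)C[C@@H](C)[C@H](C)[C@@H](O[Si](C)(C)C(C)(C)C)c1cc(OC)c(OC)c(OC)c12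
F2 | step 12 | 5′-hydroxy derivative of F1 (α′-hydroxy enone, epimers) | COC1=CC2(CC(O)C1=O)C[C@@H](C)[C@H](C)[C@@H](O[Si](C)(C)C(C)(C)C)c1cc(OC)c(OC)c(OC)c12
F3 | step 7 | (4R,5S,6R)-6-(2-bromo-3,4,5-trimethoxyphenyl)-4,5-dimethyloxan-2-ol (anomers) | OC1C[C@@H](C)[C@H](C)[C@@H](O1)c2cc(OC)c(OC)c(OC)c2Br
F4 | step 7 | (1R,2S,3R)-1-(2-bromo-3,4,5-trimethoxyphenyl)-2,3-dimethylhex-5-en-1-ol | C=CC[C@@H](C)[C@H](C)[C@@H](O)c1cc(OC)c(OC)c(OC)c1Br
F5 | step 7 | tert-butyldimethylsilyl ether of F4 | C=CC[C@@H](C)[C@H](C)[C@@H](O[Si](C)(C)C(C)(C)C)c1cc(OC)c(OC)c(OC)c1Br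
F6 | step 7 | (7R,8S,9R)-9-[(tert-butyldimethylsilyl)oxy]-2,3,4-trimethoxy-7,8-dimethyl-5-methylidene-6,7,8,9-tetrahydro-5H-benzo[7]annulene | C=C1C[C@@H](C)[C@H](C)[C@@H](O[Si](C)(C)C(C)(C)C)c2cc(OC)c(OC)c(OC)c12
F7 | step 7 | [(7R,8S,9R)-9-[(tert-butyldimethylsilyl)oxy]-2,3,4-trimethoxy-7,8-dimethyl-6,7,8,9-tetrahydro-5H-benzo[7]annulen-5-yl]methanol (C5 epimers) | OCC1C[C@@H](C)[C@H](C)[C@@H](O[Si](C)(C)C(C)(C)C)c2cc(OC)c(OC)c(OC)c12
F8 | step 8 | (7R,8S,9R)-9-[(tert-butyldimethylsilyl)oxy]-2,3,4-trimethoxy-7,8-dimethyl-6,7,8,9-tetrahydro-5H-benzo[7]annulene-5-carbonitrile (C5 epimers) | N#CC1C[C@@H](C)[C@H](C)[C@@H](O[Si](C)(C)C(C)(C)C)c2cc(OC)c(OC)c(OC)c12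
F9 | step 13 | 5′-(phenylselanyl) derivative of 19 | COC1=CC2(CC(OC)([Se]c3ccccc3)C1=O)C[C@@H](C)[C@H](C)[C@@H](O[Si](C)(C)C(C)(C)C)c1cc(OC)c(OC)c(OC)c12
F10 | step 1 | (R)-4-benzyl-3-[(2R,3R)-3-(2-bromo-3,4,5-trimethoxyphenyl)-3-hydroxy-2-methylpropanoyl]oxazolidin-2-one | O=C1OC[C@@H](Cc2ccccc2)N1C(=O)[C@H](C)[C@@H](O)c1cc(OC)c(OC)c(OC)c1Br
F11 | step 1 | (1R,2S)-1-(2-bromo-3,4,5-trimethoxyphenyl)-2-methylpropane-1,3-diol | OC[C@H](C)[C@@H](O)c1cc(OC)c(OC)c(OC)c1Br
F12 | step 1 | (2R,3R)-3-(2-bromo-3,4,5-trimethoxyphenyl)-3-hydroxy-2-methylpropanal | O=C[C@H](C)[C@@H](O)c1cc(OC)c(OC)c(OC)c1Br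
A1 | alternative 1 | 7-deoxy spirodienone with C8=C8′ double bond (achiral) | COC1=CC2(C=C(OC)C1=O)CC(C)=C(C)Cc1cc(OC)c(OC)c(OC)c12
A2 | alternative 1 | 4-hydroxy-2,6-dimethoxy-4-(2,3,4-trimethoxyphenyl)cyclohexa-2,5-dien-1-one | COC1=CC(O)(C=C(OC)C1=O)c1ccc(OC)c(OC)c1OC
A3 | alternative 1 | 2,3-dimethylbuta-1,3-diene | C=C(C)C(C)=C
A4 | alternative 2 | trans-8,8′-dimethyl C7 ketone of the spirodienone | COC1=CC2(C=C(OC)C1=O)C[C@@H](C)[C@H](C)C(=O)c1cc(OC)c(OC)c(OC)c12
A5 | alternative 2 | ring C enone of the spirodienone (C7 ketone, C8=C8′, no methyl groups) | COC1=CC2(C=C(OC)C1=O)CC=CC(=O)c1cc(OC)c(OC)c(OC)c12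
A6 | alternative 3 | methyl (7S,8R)-2,3,4-trimethoxy-7,8-dimethyl-9-oxo-6,7,8,9-tetrahydro-5H-benzo[7]annulene-5-carboxylate (C5 epimers) | O=C1C[C@@H](C)[C@H](C)C(C(=O)OC)c2cc(OC)c(OC)c(OC)c12
A7 | alternative 3 | methyl (2S,3R)-2,3-dimethyl-5-oxocyclopentane-1-carboxylate (trans-dimethyl) | O=C1C[C@@H](C)[C@H](C)C1C(=O)OC
A8 | alternative 3 | 2,3,4-trimethoxy-6-(trimethylsilyl)phenyl trifluoromethanesulfonate | COc1cc([Si](C)(C)C)c(OS(=O)(=O)C(F)(F)F)c(OC)c1OC
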